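- Gamma and theta share one charge and one cold start; they part at 20 h, when gamma goes to 40 °C and theta stays at 0 °C.

| flask | left-handed substrate | right-handed substrate | gas | free catalyst | impurity | temperature | remark | time |
|---|---|---|---|---|---|---|---|---|
| Saturday's | 0.62 M | 0.62 M | 36 mM (held) | 8 mM | 1.7 mM | 10 °C | run made earlier |  |
| Thursday's | 0.62 M | 0.62 M | 36 mM (held) | 18 mM | 1.7 mM | 32 °C | run made earlier |  |
| gamma | 0.62 M | 0.62 M | 36 mM (held) | 12 mM | 1.7 mM |  | at 0 °C until 20 h, from then on at 40 °C | 3.0 d |
| theta | 0.62 M | 0.62 M | 36 mM (held) | 12 mM | 1.7 mM |  | at 0 °C throughout | 3.0 d |

- Saturday's (time / d: left-handed product / %, left-handed substrate / %): 0.500: 28.4, 5.3; 1.04: 26.6, 0; 1.67: 27.3, 0.2; 2.50: 29.3, 0.5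
- Thursday's (time / h: left-handed product / %, left-handed substrate / %): 1.33: 6.1, 40.8; 3.00: 11.6, 29.2; 8.00: 25.1, 0.4; 20.0: 32.3, 0

(standard deviation of a reading: 0.3 percentage points)

- free catalyst is single-handed; left-handed substrate and right-handed substrate are mirror images of each other, charged as a racemate, each of them at the stated concentration
- at the start none of reagent is dissolved
- the earlier runs were read with a standard deviation of 0.3 percentage points
- on the list of suspects stand: free catalyst + impurity -> spent catalyst; gas <-> reagent; left-handed product <-> right-handed product; reagent + free catalyst + left-handed substrate -> free catalyst + left-handed product; reagent + free catalyst + right-handed substrate -> free catalyst + right-handed product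

* which of the two ends with the higher amount of left-handed product, in percent of the left-handed substrate and right-handed substrate together charged ("neither" if they lie within 2 percentage points) (gamma / theta / neither)
* left-handed product at the end, in percent of the left-handed substrate and right-handed substrate together charged, gamma
* left-handed product at the end, in percent of the left-handed substrate and right-handed substrate together charged, theta

- Left-handed substrate reacts first: Saturday's reads 0 % at 1.04 d, Thursday's 0.4 % at 8.00 h. Saturday's left-handed product then falls to 26.6 %, so it is crossing to right-handed product.
- Take that crossing as an even split, in theta too. Then [right-handed substrate] is what the two products leave, twice left-handed product subtracted from the whole, and its pseudo-first-order decay can be read after those times.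
- Saturday's gives 0.0840 /d and Thursday's 0.683 /d.
- Assume impurity removes its own amount of free catalyst, leaving 6.30 mM and 16.3 mM. Per free catalyst, Thursday's is then faster by a factor 3.14, which you spread geometrically over temperature.
- With 10.3 mM in theta, this gives 8.50 d, the right-hand half-life. In gamma's hot stretch it is 1.06 d.
- Start both from Saturday's 46.8 % right-handed substrate. Theta counts 0.231 half-lives from 1.04 d and gamma 2.04 from 20 h. Because gamma counts more, you expect gamma higher: 44.3 % against 30.1 % in theta.
- The forecast lies below your figures: it says gamma, 43 % and 28 %, holding that “Racemization is complete in both flasks by the end”.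
- The simulation gives gamma, with 43.2 % in gamma and 29.2 % in theta.

    free catalyst + impurity → spent catalyst (k = 0.430 /M/s, Ea = 52.0 kJ/mol)
    gas ⇌ reagent, rate k2*(csat - [reagent]) (kL = 7.10 × 10⁻⁴ /s)
    left-handed product ⇌ right-handed product (k = 8.00 × 10⁻⁶ /s, Ea = 92.0 kJ/mol)
    reagent + free catalyst + left-handed substrate → free catalyst + left-handed product (k = 0.250 /M²/s, Ea = 48.0 kJ/mol)
    reagent + free catalyst + right-handed substrate → free catalyst + right-handed product (k = 0.00250 /M²/s, Ea = 37.0 kJ/mol)
    (constants at 0 °C)

- Now take a flask like theta kept at 25 °C. Your right-hand half-life shrinks from 8.50 d to 2.31 d. Start the count at Thursday's 8.00 h, from 49.8 % right-handed substrate, and 1.15 half-lives remain. That leaves 22.4 % right-handed substrate and 38.8 % left-handed product. The flask holds 22.5 % right-handed substrate, 38.9 % right-handed product and 38.7 % left-handed product.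

The readings were computed with made-up constants.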